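**Plan**

1. The target is a meso compound (mirror plane through the C(OH)(acyl) carbon and the midpoint of the C=C), so only relative configuration has to be set and every chiral intermediate may be racemic.
2. Retrosynthetic cuts, in order: the side-chain C=O (back to CH–OH) and the two acetates with the second ring carbinol (back to a ring ketone); then the ring bond between one acetoxy-bearing CH and its olefinic neighbour CH, which leads to 3-(1-hydroxyundecyl)-4H-pyran-4-one; last the bond from pyranone C3 to the side chain (aldol with undecanal).
3. Enabling feature: the five carbons of the cyclopentene are C2–C6 of a 4H-pyran-4-one whose ring oxygen O1 already sits on the future carbinol CH. Its cross-conjugated dienone O1–C2=C3–C4(=O)–C5=C6 closes C2–C6 on irradiation, so the six-membered oxygen ring contracts to the carbocycle and O1 stays as that hydroxyl.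
4. Forward order: aldol joins the chain to a dihydropyranone; dehydrogenation gives the pyranone ring; photochemical closure with capture of water gives the cyclopentenone ring; a temporary dioxolane ring masks the side-chain diol during ketone reduction and acetylation and is removed before the final oxidation.
5. Stereochemistry: water enters anti to the transient oxirane (tertiary OH trans to the first ring carbinol, side chain cis to it); hydride then adds anti to the side chain (second ring carbinol cis to the first); the side-chain carbinol centre is never controlled because it ends as C=O.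

Key step: step 3

Remark: racemates are drawn as one enantiomer with relative configuration; where the side-chain carbinol carbon carries no descriptor, both epimers are meant.

**Route**

Step 1
Reactants: 1 2,3-dihydro-4H-pyran-4-one; 2 undecanal
Product: 4 3-(1-hydroxyundecyl)-2,3-dihydro-4H-pyran-4-one (racemic; both diastereomers), via lithium enolate 3 (not isolated)
Conditions: LiN(iPr)2, THF, −78 °C; then 2, −78 °C; AcOH quench
Reagents that add atoms: none
Why: Kinetic deprotonation of the vinylogous ester at its only enolizable carbon (C3) followed by directed aldol addition; the two new stereocentres need no control because C3 becomes sp2 in step 2 and the carbinol carbon ends as the ketone.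

Step 2
Reactants: 4 3-(1-hydroxyundecyl)-2,3-dihydro-4H-pyran-4-one
Product: 7 3-(1-hydroxyundecyl)-4H-pyran-4-one (racemic), via bis(trimethylsilyl) dienol ether 5 (not isolated), via pyranone trimethylsilyl ether 6 (not isolated)
Conditions: Me3SiOTf, Et3N, CH2Cl2, 0 °C, pentane work-up; DDQ, CH2Cl2, 0 °C to rt; 1 M HCl, THF
Reagents that add atoms: none
Why: Soft enolization gives the 4-silyloxy-2H-pyran, DDQ abstracts hydride from C2 (allylic and next to the ring oxygen) because this gives the aromatic 4-silyloxypyrylium ion, which loses silicon to the pyranone (dehydrogenation of a silyl enol ether), and the acidic work-up frees the side-chain hydroxyl.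

Step 3
Reactants: 7 3-(1-hydroxyundecyl)-4H-pyran-4-one
Product: 10 trans-4,5-dihydroxy-5-(1-hydroxyundecyl)cyclopent-2-en-1-one (racemic; 4-OH cis to the side chain; both side-chain epimers), via oxabicyclic hydroxyallyl cation 8 (not isolated), via epoxy enol 9 (not isolated)
Conditions: hν (254 nm, quartz), aq. H2SO4 (ca. 1 M)/MeCN, Ar, rt
Reagents that add atoms: water, O
Why: The excited 4-hydroxypyrylium ion (protonated pyranone) undergoes 4π electrocyclization between C2 and C6 to the cis-fused 6-oxabicyclo[3.1.0]hexenyl cation 8 (a 2-hydroxyallyl cation over C3–C4–C5 fused to an oxirane), water adds to the allyl terminus C3, and the enol 9 opens the oxirane at C6 to give the 4-hydroxycyclopent-2-enone. The closest known reaction type is the photochemical ring contraction of 4-pyranones and 4-hydroxypyrylium ions in hydroxylic media to trans-4,5-dihydroxycyclopent-2-enones, a photochemical Nazarov-type closure of a hydroxypentadienyl cation. The five-membered carbocycle is closed by disrotatory 4π electrocyclization of the five-carbon pentadienyl cation (C2 to C6), and the three-membered oxirane formed by the same bond is opened again within the step. Both new ring stereocentres are substrate-controlled: the oxygen on the ring CH is the former ring oxygen on the oxirane face, and water must add to C3 from the opposite face, which places the tertiary hydroxyl trans to it and the side chain cis to it, while the side-chain carbinol centre has no influence and stays a mixture. The step needs capture at the substituted terminus C3 instead of C5 and capture instead of transposition to a 2-pyranone; the alkyl substituent localizes positive charge at C3 (tertiary-type terminus, as in kinetic hydrolysis of unsymmetrical allyl cations) and the large excess of water in dilute acid should favour capture. Irradiation is stopped before full conversion because the product enone also absorbs.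

Step 4
Reactants: 10 trans-4,5-dihydroxy-5-(1-hydroxyundecyl)cyclopent-2-en-1-one
Product: 11 4-decyl-9-hydroxy-2,2-dimethyl-1,3-dioxaspiro[4.4]non-7-en-6-one (racemic; 9-OH trans to O1; both C4 epimers)
Conditions: Me2C(OMe)2, PPTS (cat.), acetone, rt
Reagents that add atoms: 2,2-dimethoxypropane, COC(C)(C)OC
Why: Thermodynamic ketalization should take the vicinal tertiary/secondary diol as a five-membered dioxolane (the ring diol is trans and cannot be bridged, and a six-membered dioxane with the ring carbinol is less favoured for an acetone ketal), which masks the future ketone carbon and leaves the ring hydroxyl free.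

Step 5
Reactants: 11 4-decyl-9-hydroxy-2,2-dimethyl-1,3-dioxaspiro[4.4]non-7-en-6-one
Product: 12 4-decyl-2,2-dimethyl-1,3-dioxaspiro[4.4]non-7-ene-6,9-diol (racemic; 6-OH and 9-OH cis to each other and trans to O1)
Conditions: NaBH4, CeCl3·7H2O, MeOH, −78 °C
Reagents that add atoms: none
Why: Luche 1,2-reduction of the enone, in which hydride should enter from the face of the dioxolane oxygen, opposite to the bulkier side-chain carbon of the spiro centre and opposite to the ring hydroxyl (the usual cis outcome for 4-oxygenated cyclopentenones), so that the new carbinol is cis to both.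

Step 6
Reactants: 12 4-decyl-2,2-dimethyl-1,3-dioxaspiro[4.4]non-7-ene-6,9-diol
Product: 13 4-decyl-2,2-dimethyl-1,3-dioxaspiro[4.4]non-7-ene-6,9-diyl diacetate (racemic)
Conditions: Ac2O, pyridine, DMAP (cat.), CH2Cl2, 0 °C to rt
Reagents that add atoms: acetic anhydride, CC(=O)OC(C)=O
Why: Standard acylation of the two secondary allylic alcohols, which touches no stereocentre.

Step 7
Reactants: 13 4-decyl-2,2-dimethyl-1,3-dioxaspiro[4.4]non-7-ene-6,9-diyl diacetate
Product: 14 2-hydroxy-2-(1-hydroxyundecyl)cyclopent-4-ene-1,3-diyl diacetate (racemic; acetoxy groups cis to each other and to the side chain)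
Conditions: CF3CO2H/H2O (4:1), CH2Cl2, 0 °C
Reagents that add atoms: none
Why: Acid hydrolysis of the ketal, which the acetates should survive in the cold; acid is chosen over base so that acetyl migration to the freed side-chain hydroxyl stays slow, and the tertiary hydroxyl is trans to both acetates and cannot accept an acetyl group through a cyclic orthoester.

Step 8
Reactants: 14 2-hydroxy-2-(1-hydroxyundecyl)cyclopent-4-ene-1,3-diyl diacetate
Product: 15 2-hydroxy-2-undecanoylcyclopent-4-ene-1,3-diyl diacetate (meso; target)
Conditions: IBX, DMSO, rt
Reagents that add atoms: none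
Why: IBX oxidizes the secondary alcohol of a secondary/tertiary 1,2-diol to the α-hydroxy ketone without C–C cleavage and leaves the tertiary alcohol, the acetates and the alkene untouched, so the last uncontrolled stereocentre disappears and the meso target results.

**Compound list**

1 | 2,3-dihydro-4H-pyran-4-one | O=C1CCOC=C1 | starting material
2 | undecanal | CCCCCCCCCCC=O | starting material
3 | lithium 2H-pyran-4-olate (lithium enolate of 1) | [Li+].[O-]C1=CCOC=C1 | intermediate (not isolated)
4 | 3-(1-hydroxyundecyl)-2,3-dihydro-4H-pyran-4-one (racemic; both diastereomers) | CCCCCCCCCCC(O)C1COC=CC1=O | intermediate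
5 | 4-(trimethylsilyloxy)-3-[1-(trimethylsilyloxy)undecyl]-2H-pyran | CCCCCCCCCCC(O[Si](C)(C)C)C1=C(O[Si](C)(C)C)C=COC1 | intermediate (not isolated)
6 | 3-[1-(trimethylsilyloxy)undecyl]-4H-pyran-4-one | CCCCCCCCCCC(O[Si](C)(C)C)C1=COC=CC1=O | intermediate (not isolated)
7 | 3-(1-hydroxyundecyl)-4H-pyran-4-one (racemic) | CCCCCCCCCCC(O)C1=COC=CC1=O | intermediate
8 | 3-hydroxy-2-(1-hydroxyundecyl)-6-oxabicyclo[3.1.0]hex-2-en-4-ylium (cis-fused) | CCCCCCCCCCC(O)C1=C(O)[CH+][C@@H]2O[C@H]12 | intermediate (not isolated)
9 | 2-(1-hydroxyundecyl)-6-oxabicyclo[3.1.0]hex-3-ene-2,3-diol (2-OH anti to the oxirane) | CCCCCCCCCCC(O)[C@@]1(O)[C@H]2O[C@H]2C=C1O | intermediate (not isolated)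
10 | trans-4,5-dihydroxy-5-(1-hydroxyundecyl)cyclopent-2-en-1-one (racemic; 4-OH cis to the side chain) | CCCCCCCCCCC(O)[C@@]1(O)[C@@H](O)C=CC1=O | intermediate
11 | 4-decyl-9-hydroxy-2,2-dimethyl-1,3-dioxaspiro[4.4]non-7-en-6-one (racemic; 9-OH trans to O1) | CCCCCCCCCCC1OC(C)(C)O[C@@]12[C@@H](O)C=CC2=O | intermediate
12 | 4-decyl-2,2-dimethyl-1,3-dioxaspiro[4.4]non-7-ene-6,9-diol (racemic; both OH trans to O1) | CCCCCCCCCCC1OC(C)(C)O[C@@]12[C@@H](O)C=C[C@H]2O | intermediate
13 | 4-decyl-2,2-dimethyl-1,3-dioxaspiro[4.4]non-7-ene-6,9-diyl diacetate (racemic) | CCCCCCCCCCC1OC(C)(C)O[C@@]12[C@@H](OC(C)=O)C=C[C@H]2OC(C)=O | intermediate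
14 | 2-hydroxy-2-(1-hydroxyundecyl)cyclopent-4-ene-1,3-diyl diacetate (racemic; acetoxy groups cis to each other and to the side chain) | CCCCCCCCCCC(O)[C@@]1(O)[C@@H](OC(C)=O)C=C[C@H]1OC(C)=O | intermediate
15 | 2-hydroxy-2-undecanoylcyclopent-4-ene-1,3-diyl diacetate (meso; acetoxy groups cis to each other and to the acyl group, tertiary OH trans to both) | CCCCCCCCCCC(=O)[C@@]1(O)[C@@H](OC(C)=O)C=C[C@H]1OC(C)=O | target

**Step count and risks**

Total steps: 8. Longest linear sequence: 8 (1 to 15).

Steps most likely to fail:

Step 3. Water may add to the unsubstituted terminus (C5) of the hydroxyallyl cation instead of C3, the free side-chain carbinol may send a hydride to C3 (semipinacol shift), or the enone may be photolysed further. The fallback replaces intermolecular capture by neighbouring-group capture. It sets out from 7, which is acetylated (Ac2O, pyridine, DMAP) to 1-(4-oxo-4H-pyran-3-yl)undecyl acetate F1. On irradiation under the same conditions the ester carbonyl oxygen should close onto C3 of the cation as a five-membered 1,3-dioxolan-2-ylium ion, still anti to the oxirane, which fixes the site of attack and blocks the hydride shift. Hydrolysis of that ion gives 1-(1,5-dihydroxy-2-oxocyclopent-3-en-1-yl)undecyl acetate F2 (acetyl on the side-chain oxygen), and acid methanolysis (HCl in MeOH) removes the acetate and comes back to the route at 10.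

Step 4. Ketalization may take the side-chain hydroxyl together with the ring hydroxyl (six-membered ketal) instead of the vicinal diol, so that the wrong hydroxyl is left free. The fallback avoids diol protection altogether. It sets out from 10, which with Bu2SnO (toluene, reflux, removal of water) should give the five-membered stannylene acetal of the vicinal diol, 2,2-dibutyl-4-decyl-9-hydroxy-1,3-dioxa-2-stannaspiro[4.4]non-7-en-6-one F3. Br2 (CH2Cl2, rt) oxidizes the secondary carbinol of F3 and gives trans-4,5-dihydroxy-5-undecanoylcyclopent-2-en-1-one F4. Luche reduction, in which the enone should react faster than the hindered saturated ketone next to the quaternary carbon, gives 2-undecanoylcyclopent-4-ene-1,2,3-triol F5, and Ac2O/pyridine acetylates its two secondary hydroxyls and comes back to the route at 15.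

Step 5. Facial selectivity may be poor or reversed if hydride enters anti to the C–O bond of the spiro centre, giving the carbinol trans to the ring hydroxyl. The fallback sets the carbinol by inversion instead of by hydride direction. It sets out from 11, which is acetylated (Ac2O, pyridine) to 4-decyl-2,2-dimethyl-6-oxo-1,3-dioxaspiro[4.4]non-7-en-9-yl acetate F6. Luche reduction then gives the epimeric alcohol 4-decyl-6-hydroxy-2,2-dimethyl-1,3-dioxaspiro[4.4]non-7-en-9-yl acetate F7 (6-OH trans to 9-OAc), and a Mitsunobu reaction with acetic acid (PPh3, DIAD, THF) inverts this carbinol and comes back to the route at 13.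

**Further compounds**

F1 | step 3 | 1-(4-oxo-4H-pyran-3-yl)undecyl acetate | CCCCCCCCCCC(OC(C)=O)C1=COC=CC1=O
F2 | step 3 | 1-(1,5-dihydroxy-2-oxocyclopent-3-en-1-yl)undecyl acetate (racemic; ring hydroxyls trans) | CCCCCCCCCCC(OC(C)=O)[C@@]1(O)[C@@H](O)C=CC1=O
F3 | step 4 | 2,2-dibutyl-4-decyl-9-hydroxy-1,3-dioxa-2-stannaspiro[4.4]non-7-en-6-one | CCCCCCCCCCC1O[Sn](CCCC)(CCCC)O[C@@]12[C@@H](O)C=CC2=O
F4 | step 4 | trans-4,5-dihydroxy-5-undecanoylcyclopent-2-en-1-one (racemic) | CCCCCCCCCCC(=O)[C@@]1(O)[C@@H](O)C=CC1=O
F5 | step 4 | 2-undecanoylcyclopent-4-ene-1,2,3-triol (meso; 1-OH and 3-OH cis to the acyl group) | CCCCCCCCCCC(=O)[C@@]1(O)[C@@H](O)C=C[C@H]1O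
F6 | step 5 | 4-decyl-2,2-dimethyl-6-oxo-1,3-dioxaspiro[4.4]non-7-en-9-yl acetate | CCCCCCCCCCC1OC(C)(C)O[C@@]12[C@@H](OC(C)=O)C=CC2=O
F7 | step 5 | 4-decyl-6-hydroxy-2,2-dimethyl-1,3-dioxaspiro[4.4]non-7-en-9-yl acetate (6-OH trans to 9-OAc) | CCCCCCCCCCC1OC(C)(C)O[C@@]12[C@@H](OC(C)=O)C=C[C@@H]2O
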